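**Plan**
Retrosynthesis: the tiglate and the silyl groups are removed first; ring B is opened at C8–C9 (enyne), the side chain is cut at C9=C11 (aldehyde plus an (R)-linalool-derived C11–C16 ylide), C18 is cut from C4 (cyclopropane), and ring A is cut at C5–C10 and C1–C2.
Enabling feature: in ring A the quaternary C10 lies next to C5 and carries two one-carbon branches (C20 and the arm C9), which is the α-carbon of a 2-(oxymethyl)acrolein with C1 as its CH2 terminus; C2–C5, with C19 on C4 and the C6–C8 chain on C5, is the diene.
Forward: dienophile (steps 1–2), diene (3–6), ring A by cycloaddition (7), CHO to C20 methyl, quaternary C4, C8 alkyne, C19 tiglate, C9 aldehyde (8–17), side-chain salt (18–22), Wittig union, ring B by reductive enyne cyclisation, desilylation (23–25).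
Stereochemistry: C10 from the chiral oxazaborolidinium catalyst, C5 from the endo mode, C4 from α-face methylene delivery, C9 from a chair-like 6-exo insertion, C13 from (R)-linalool.

Key step: step 7

Remark (assumption on the chemistry): the enal is taken to bind the cationic oxazaborolidine as other α-substituted acroleins do; on that model the catalyst made from (R)-diphenylprolinol gives 10, and the one from (S)-diphenylprolinol would give its antipode.
Convention: labdane numbering (C1–C20) is used for all intermediates; α and β refer to the usual labdane drawing with the C20 methyl group β.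

Step 1
Reactants: 1 2-methylenepropane-1,3-diol
Product: 2 2-[(triisopropylsilyloxy)methyl]prop-2-en-1-ol
Conditions: NaH (1.0 equiv), THF, 0 °C; TIPSCl (1.0 equiv), 0 → 23 °C
Reagents that add atoms: triisopropylsilyl chloride, CC(C)[Si](Cl)(C(C)C)C(C)C
Why: O-silylation of the sparingly soluble monosodium alkoxide of a symmetrical diol stops after one silyl group (monoprotection by the alkoxide method), leaving one allylic hydroxyl.

Step 2
Reactants: 2 2-[(triisopropylsilyloxy)methyl]prop-2-en-1-ol
Product: 3 2-[(triisopropylsilyloxy)methyl]prop-2-enal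
Conditions: MnO2 (15 equiv), CH2Cl2, 23 °C
Reagents that add atoms: none
Why: MnO2 oxidation of a primary allylic alcohol stops at the enal and does not touch the silyl ether.

Step 3
Reactants: 4 pent-4-yn-1-ol
Product: 5 hex-2-yne-1,6-diol
Conditions: n-BuLi (2.1 equiv), THF, −78 → 0 °C; (CH2O)n, 0 → 23 °C; aq. NH4Cl
Reagents that add atoms: paraformaldehyde (as formaldehyde), C=O
Why: The lithium alkoxide–acetylide dianion reacts at carbon with formaldehyde (acetylide hydroxymethylation), which installs the future C19 as a propargylic alcohol.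

Step 4
Reactants: 5 hex-2-yne-1,6-diol
Product: 6 (E)-2-(tributylstannyl)hex-2-ene-1,6-diol
Conditions: Bu3SnH (1.1 equiv, slow addition), PdCl2(PPh3)2 (2 mol%), THF, 0 → 23 °C
Reagents that add atoms: tributyltin hydride, CCCC[SnH](CCCC)CCCC
Why: Palladium-catalysed hydrostannation adds H and Sn syn across the alkyne and, in 2-alkyn-1-ols, puts tin on the carbon next to the hydroxymethyl group, so the C6–C8 chain ends up cis to CH2OH and trans to tin.

Step 5
Reactants: 6 (E)-2-(tributylstannyl)hex-2-ene-1,6-diol
Product: 7 (E)-tributyl[1,6-bis(4-methoxybenzyloxy)hex-2-en-2-yl]stannane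
Conditions: NaH (2.5 equiv), PMBCl (2.4 equiv), Bu4NI (cat.), THF/DMF, 0 → 23 °C
Reagents that add atoms: 4-methoxybenzyl chloride, COc1ccc(CCl)cc1
Why: Williamson etherification of both primary alkoxides, the vinylstannane being inert to NaH, gives two PMB ethers that can later be removed together.

Step 6
Reactants: 7 (E)-tributyl[1,6-bis(4-methoxybenzyloxy)hex-2-en-2-yl]stannane; 8 vinyl bromide
Product: 9 (3Z)-7-(4-methoxybenzyloxy)-3-[(4-methoxybenzyloxy)methyl]hepta-1,3-diene
Conditions: Pd(PPh3)4 (5 mol%), CuI (10 mol%), CsF (2 equiv), DMF, 45 °C, sealed tube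
Reagents that add atoms: none
Why: Stille coupling transfers the alkenyl group with retention of geometry, copper iodide and fluoride speeding up transmetalation of the hindered α-substituted vinylstannane, so the vinyl group arrives trans to the C6–C8 chain.

Step 7
Reactants: 3 2-[(triisopropylsilyloxy)methyl]prop-2-enal; 9 (3Z)-7-(4-methoxybenzyloxy)-3-[(4-methoxybenzyloxy)methyl]hepta-1,3-diene
Product: 10 (1R,2S)-2-[3-(4-methoxybenzyloxy)propyl]-3-[(4-methoxybenzyloxy)methyl]-1-[(triisopropylsilyloxy)methyl]cyclohex-3-ene-1-carbaldehyde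
Conditions: N-protonated B-(o-tolyl)oxazaborolidine triflimide [from (R)-α,α-diphenylprolinol and o-tolylboronic acid (as boroxine), toluene, reflux, −H2O; then HNTf2, CH2Cl2, −25 °C] (20 mol%), CH2Cl2, −78 → −40 °C
Reagents that add atoms: none
Why: The boron cation binds the formyl oxygen of 3 syn to the formyl hydrogen (with a formyl C–H···O contact to the ring oxygen), lowers the LUMO of the s-trans enal and lets one phenyl group cover one face of the C10=C1 bond; a concerted, asynchronous [4+2] cycloaddition with the s-cis diene follows, the closest known reaction type being the cationic oxazaborolidine-catalysed Diels–Alder reaction of 2-substituted acroleins with acyclic dienes. Ring A closes as a six-membered carbocycle by intermolecular [4π+2π] cycloaddition in which the C1–C2 bond forms ahead of the C5–C10 bond. C10 is controlled by the catalyst: the cation made from (R)-diphenylprolinol leaves open the face of C10 on which CHO, C1 and CH2OTIPS run anticlockwise as seen from the incoming C5. C5 is controlled relative to C10 by the endo mode (activated formyl group under the diene, bulky silyloxymethyl arm outside) together with the fixed geometry of the C4=C5 bond, so the C6 chain and the formyl group end up cis. The step needs ortho regiochemistry (C10 to the substituted terminus C5), which the substrate secures because the unsubstituted C2 is the more nucleophilic terminus and the positive charge developing in the asynchronous transition state is best carried by the alkyl-substituted C5, the CH2OPMB group on C4 being too weak a donor to reverse this; it also needs endo selectivity, because the formyl carbon must be the arm cis to C6 (it becomes the β methyl C20) and the silyloxymethyl carbon the trans arm (it becomes C9).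

Step 8
Reactants: 10 ring A aldehyde
Product: 11 (E)-tosylhydrazone of 10
Conditions: TsNHNH2 (1.1 equiv), MeOH/THF, 23 → 40 °C
Reagents that add atoms: p-toluenesulfonyl hydrazide, Cc1ccc(cc1)S(=O)(=O)NN
Why: Condensation of the non-enolisable neopentyl aldehyde with tosylhydrazide gives the tosylhydrazone without risk to C10 and prepares C20 for deoxygenation.

Step 9
Reactants: 11 (E)-tosylhydrazone of 10
Product: 14 C20-methyl ring A triether (10 with CH3 in place of CHO), via alkyl tosylhydrazine 12 (not isolated), via alkyl diazene 13 (not isolated)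
Conditions: catecholborane (3 equiv), CHCl3, 0 °C; then NaOAc·3H2O, reflux
Reagents that add atoms: none
Why: Caglioti-type tosylhydrazone reduction with catecholborane, in which hydride adds to C=N, acetate-induced loss of sulfinate gives the diazene and loss of N2 leaves the C20 methyl group, runs under conditions that spare the alkene and the PMB and TIPS ethers.

Step 10
Reactants: 14 C20-methyl ring A triether
Product: 15 ring A allylic diol (C19 and C8 hydroxyls free)
Conditions: DDQ (2.5 equiv), CH2Cl2/pH 7 buffer (10:1), 0 → 23 °C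
Reagents that add atoms: none
Why: Oxidative PMB cleavage (hydride abstraction by DDQ, then hydrolysis of the oxocarbenium ions) frees the allylic C19 and the C8 hydroxyls while the TIPS ether stays.

Step 11
Reactants: 15 ring A allylic diol
Product: 16 3α,4α-methano diol (cyclopropane on the α face)
Conditions: Et2Zn (5 equiv), CH2I2 (10 equiv), CH2Cl2, −10 → 23 °C
Reagents that add atoms: diiodomethane, ICI
Why: Hydroxyl-accelerated Simmons–Smith cyclopropanation (Et2Zn/CH2I2 variant) of the allylic zinc alkoxide delivers methylene to the α face of C3=C4, because the β face is covered by the C6 chain on C5 (pseudoaxial to avoid A(1,2) strain with the CH2O group) and by the β C20 methyl, and this fixes C4 and C3.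

Step 12
Reactants: 16 3α,4α-methano diol
Product: 17 diol with quaternary C4 (4α-methyl, 4β-hydroxymethyl)
Conditions: H2 (3 atm), PtO2 (20 mol%), AcOH, 23 °C
Reagents that add atoms: none
Why: Catalytic cyclopropane hydrogenolysis cleaves the least substituted and most exposed bond (C3–CH2), so the α methylene becomes the α methyl C18 on the quaternary C4 whose configuration is not touched, and the TIPS ether is stable in acetic acid.

Step 13
Reactants: 17 diol with quaternary C4
Product: 18 C8 aldehyde with free C19 hydroxyl
Conditions: TEMPO (10 mol%), PhI(OAc)2 (1.1 equiv), CH2Cl2, 0 → 23 °C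
Reagents that add atoms: none
Why: TEMPO/oxoammonium oxidation is very sensitive to steric hindrance, so the unhindered C8 primary alcohol is oxidised to the aldehyde while the neopentyl, axial C19 hydroxyl is left.

Step 14
Reactants: 18 C8 aldehyde with free C19 hydroxyl
Product: 19 C8≡C17 alkyne with free C19 hydroxyl
Conditions: dimethyl (1-diazo-2-oxopropyl)phosphonate (1.3 equiv), K2CO3 (2 equiv), MeOH, 0 → 23 °C
Reagents that add atoms: dimethyl (1-diazo-2-oxopropyl)phosphonate, COP(=O)(OC)C(=[N+]=[N-])C(C)=O
Why: Seyferth–Gilbert homologation in the Ohira–Bestmann form converts the aldehyde into the terminal alkyne C8≡C17 (olefination, loss of N2, 1,2-shift in the alkylidene carbene) and tolerates the free hydroxyl.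

Step 15
Reactants: 19 C8≡C17 alkyne with free C19 hydroxyl; 20 tigloyl chloride
Product: 21 C19 tiglate of 19
Conditions: pyridine (3 equiv), DMAP (0.2 equiv), CH2Cl2, 0 → 40 °C
Reagents that add atoms: none
Why: DMAP-catalysed acylation of the only free hydroxyl (C19) by the acid chloride, with pyridine as a base too weak to form the vinylketene, keeps the E enoate.

Step 16
Reactants: 21 C19 tiglate of 19
Product: 22 C9 alcohol
Conditions: HF·pyridine, pyridine, THF, 0 → 23 °C
Reagents that add atoms: none
Why: Fluoride-driven Si–O cleavage frees the neopentyl C9 hydroxyl under non-basic conditions that leave the tiglate and the terminal alkyne alone.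

Step 17
Reactants: 22 C9 alcohol
Product: 23 C9 aldehyde
Conditions: Dess–Martin periodinane (1.5 equiv), CH2Cl2, 23 °C
Reagents that add atoms: none
Why: Dess–Martin oxidation turns the hindered neopentyl alcohol into the non-enolisable C9 aldehyde without affecting the ester, the alkyne or the neighbouring stereocentres.

Step 18
Reactants: 24 (R)-linalool
Product: 25 (R)-linalool triethylsilyl ether
Conditions: TESOTf (1.2 equiv), 2,6-lutidine (2 equiv), CH2Cl2, −78 → 0 °C
Reagents that add atoms: triethylsilyl trifluoromethanesulfonate, CC[Si](CC)(CC)OS(=O)(=O)C(F)(F)F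
Why: A silyl triflate with a hindered base silylates the tertiary allylic alcohol on oxygen without ionising it, so C13 keeps its configuration.

Step 19
Reactants: 25 (R)-linalool triethylsilyl ether
Product: 26 (R)-4-methyl-4-(triethylsilyloxy)hex-5-enal
Conditions: O3 (1 equiv), CH2Cl2, −78 °C (Sudan Red 7B end point); Me2S, −78 → 23 °C
Reagents that add atoms: ozone, [O-][O+]=O
Why: Ozonolysis is chemoselective for the electron-rich trisubstituted alkene over the monosubstituted vinyl group next to the silyloxy-bearing quaternary carbon, and reductive work-up gives the aldehyde.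

Step 20
Reactants: 26 (R)-4-methyl-4-(triethylsilyloxy)hex-5-enal
Product: 29 (R)-3-methyl-3-(triethylsilyloxy)pent-4-en-1-ol, via enamine 27 (not isolated), via nor-aldehyde 28 (not isolated)
Conditions: piperidine (1.5 equiv), 4 Å MS, Et2O, 23 °C; then O3 (1 equiv), CH2Cl2, −78 °C; then NaBH4, MeOH, −78 → 0 °C
Reagents that add atoms: ozone, [O-][O+]=O
Why: One-carbon degradation by enamine ozonolysis cleaves the very electron-rich enamine C=C in preference to the vinyl group, expels the old formyl carbon as N-formylpiperidine and is followed by borohydride reduction of the β-silyloxy aldehyde in the same flask before it can eliminate.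

Step 21
Reactants: 29 (R)-3-methyl-3-(triethylsilyloxy)pent-4-en-1-ol
Product: 30 (R)-triethyl[(5-iodo-3-methylpent-1-en-3-yl)oxy]silane
Conditions: I2 (1.3 equiv), PPh3 (1.3 equiv), imidazole (2.5 equiv), CH2Cl2, 0 → 23 °C
Reagents that add atoms: iodine, II
Why: Appel-type iodination displaces the alkoxyphosphonium group of the primary alcohol by iodide in an SN2 step and leaves the tertiary silyl ether untouched.

Step 22
Reactants: 30 (R)-triethyl[(5-iodo-3-methylpent-1-en-3-yl)oxy]silane
Product: 31 (R)-[3-methyl-3-(triethylsilyloxy)pent-4-en-1-yl]triphenylphosphonium iodide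
Conditions: PPh3 (1.5 equiv), MeCN, 80 °C
Reagents that add atoms: triphenylphosphine, c1ccc(cc1)P(c1ccccc1)c1ccccc1
Why: SN2 quaternisation of the primary iodide gives the Wittig salt, whose oxygen sits γ to phosphorus so that the later ylide cannot β-eliminate.

Step 23
Reactants: 23 C9 aldehyde; 31 (R)-[3-methyl-3-(triethylsilyloxy)pent-4-en-1-yl]triphenylphosphonium iodide
Product: 33 (9Z)-8,9-seco enyne (C9=C11 alkene, C8≡C17 alkyne, 13-OTES, C19 tiglate), via ylide 32 (not isolated)
Conditions: 31 (1.5 equiv), NaHMDS (1.45 equiv), THF, −78 → 0 °C; then 23, −78 → 23 °C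
Reagents that add atoms: none
Why: Wittig olefination of the non-enolisable C9 aldehyde with the unstabilised, salt-free ylide gives the (Z)-C9=C11 alkene through the kinetic cis-oxaphosphetane, the hindered conjugated ester and the alkyne being far less reactive towards the ylide.

Step 24
Reactants: 33 (9Z)-8,9-seco enyne
Product: 34 13-O-triethylsilyl ether of the target
Conditions: Pd2(dba)3·CHCl3 (5 mol%), P(o-tol)3 (20 mol%), AcOH (2 equiv), Et3SiH (10 equiv), benzene, 23 → 40 °C
Reagents that add atoms: none
Why: In this palladium-catalysed reductive 1,7-enyne cyclisation H–Pd–OAc (from zerovalent palladium and AcOH) hydropalladates the terminal alkyne to the C8 alkenylpalladium, which inserts the C9=C11 bond 6-exo through a chair-like arrangement with the C20 methyl axial and the side chain pseudoequatorial (close to the plane of the forming C8=C17 unit), giving 9α-H, and Et3SiH reduces the C11–Pd bond.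

Step 25
Reactants: 34 13-O-triethylsilyl ether of the target
Product: 35 CNP0313179.1, (13R)-13-hydroxylabda-8(17),14-dien-19-yl (E)-2-methylbut-2-enoate
Conditions: TBAF (1.5 equiv), AcOH (1.5 equiv), THF, 0 → 23 °C
Reagents that add atoms: none
Why: Fluoride cleaves the tertiary triethylsilyl ether, and buffering with acetic acid keeps the medium neutral so that the tiglate survives and the tertiary allylic alcohol is not transposed.

**Compound list**
1 | 2-methylenepropane-1,3-diol | C=C(CO)CO | starting material
2 | 2-[(triisopropylsilyloxy)methyl]prop-2-en-1-ol | C=C(CO)CO[Si](C(C)C)(C(C)C)C(C)C | intermediate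
3 | 2-[(triisopropylsilyloxy)methyl]prop-2-enal | C=C(C=O)CO[Si](C(C)C)(C(C)C)C(C)C | intermediate
4 | pent-4-yn-1-ol | C#CCCCO | starting material
5 | hex-2-yne-1,6-diol | OCC#CCCCO | intermediate
6 | (E)-2-(tributylstannyl)hex-2-ene-1,6-diol | OC/C(=C\CCCO)[Sn](CCCC)(CCCC)CCCC | intermediate
7 | (E)-tributyl[1,6-bis(4-methoxybenzyloxy)hex-2-en-2-yl]stannane | COc1ccc(COC/C(=C\CCCOCc2ccc(OC)cc2)[Sn](CCCC)(CCCC)CCCC)cc1 | intermediate
8 | vinyl bromide (bromoethene) | C=CBr | starting material
9 | (3Z)-7-(4-methoxybenzyloxy)-3-[(4-methoxybenzyloxy)methyl]hepta-1,3-diene (C6–C8 chain trans to the vinyl group) | C=C/C(COCc1ccc(OC)cc1)=C/CCCOCc1ccc(OC)cc1 | intermediate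
10 | (1R,2S)-2-[3-(4-methoxybenzyloxy)propyl]-3-[(4-methoxybenzyloxy)methyl]-1-[(triisopropylsilyloxy)methyl]cyclohex-3-ene-1-carbaldehyde (CHO β on C10, cis to the C6 chain; 5α-H) | COc1ccc(COCCC[C@H]2C(COCc3ccc(OC)cc3)=CCC[C@@]2(CO[Si](C(C)C)(C(C)C)C(C)C)C=O)cc1 | intermediate
11 | (E)-tosylhydrazone of 10 (C20H=N–NHTs) | COc1ccc(COCCC[C@H]2C(COCc3ccc(OC)cc3)=CCC[C@@]2(CO[Si](C(C)C)(C(C)C)C(C)C)/C=N/NS(=O)(=O)c4ccc(C)cc4)cc1 | intermediate
12 | alkyl tosylhydrazine (C20H2–NH–NHTs) | COc1ccc(COCCC[C@H]2C(COCc3ccc(OC)cc3)=CCC[C@@]2(CO[Si](C(C)C)(C(C)C)C(C)C)CNNS(=O)(=O)c4ccc(C)cc4)cc1 | intermediate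
13 | alkyl diazene (C20H2–N=NH) | COc1ccc(COCCC[C@H]2C(COCc3ccc(OC)cc3)=CCC[C@@]2(CO[Si](C(C)C)(C(C)C)C(C)C)CN=N)cc1 | intermediate
14 | ring A cyclohex-3-ene: 10β-methyl, 10α-[(triisopropylsilyloxy)methyl], 5β-[3-(4-methoxybenzyloxy)propyl] (5α-H), 4-[(4-methoxybenzyloxy)methyl] | COc1ccc(COCCC[C@H]2C(COCc3ccc(OC)cc3)=CCC[C@@]2(CO[Si](C(C)C)(C(C)C)C(C)C)C)cc1 | intermediate
15 | ring A cyclohex-3-ene diol: 4-(hydroxymethyl), 5β-(3-hydroxypropyl) (5α-H), 10β-methyl, 10α-[(triisopropylsilyloxy)methyl] | OCCC[C@H]1C(CO)=CCC[C@@]1(CO[Si](C(C)C)(C(C)C)C(C)C)C | intermediate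
16 | 3α,4α-methano analogue of 15 (cyclopropane CH2 on the α face, C19 hydroxymethyl β on C4) | OCCC[C@H]1[C@]2(CO)C[C@@H]2CC[C@@]1(CO[Si](C(C)C)(C(C)C)C(C)C)C | intermediate
17 | ring A cyclohexane diol: 4α-methyl, 4β-(hydroxymethyl), 5β-(3-hydroxypropyl) (5α-H), 10β-methyl, 10α-[(triisopropylsilyloxy)methyl] | OCCC[C@H]1[C@@](C)(CO)CCC[C@@]1(CO[Si](C(C)C)(C(C)C)C(C)C)C | intermediate
18 | C8 aldehyde of 17 (3-substituted propanal, C19 hydroxyl free) | O=CCC[C@H]1[C@@](C)(CO)CCC[C@@]1(CO[Si](C(C)C)(C(C)C)C(C)C)C | intermediate
19 | alkynol: 5β-(but-3-yn-1-yl) ring A (C8≡C17), C19 hydroxyl free, C9 OTIPS | C#CCC[C@H]1[C@@](C)(CO)CCC[C@@]1(CO[Si](C(C)C)(C(C)C)C(C)C)C | intermediate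
20 | tigloyl chloride, (E)-2-methylbut-2-enoyl chloride | C/C=C(\C)C(=O)Cl | starting material
21 | C19 tiglate of 19 | C#CCC[C@H]1[C@@](C)(COC(=O)/C(C)=C/C)CCC[C@@]1(CO[Si](C(C)C)(C(C)C)C(C)C)C | intermediate
22 | C9 alcohol (10α-hydroxymethyl), C19 tiglate, C8≡C17 alkyne | C#CCC[C@H]1[C@@](C)(COC(=O)/C(C)=C/C)CCC[C@@]1(CO)C | intermediate
23 | C9 aldehyde (10α-formyl), C19 tiglate, C8≡C17 alkyne | C#CCC[C@H]1[C@@](C)(COC(=O)/C(C)=C/C)CCC[C@@]1(C=O)C | intermediate
24 | (R)-linalool, (3R)-3,7-dimethylocta-1,6-dien-3-ol | C=C[C@](C)(O)CCC=C(C)C | starting material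
25 | (R)-[(3,7-dimethylocta-1,6-dien-3-yl)oxy]triethylsilane | C=C[C@](C)(O[Si](CC)(CC)CC)CCC=C(C)C | intermediate
26 | (R)-4-methyl-4-(triethylsilyloxy)hex-5-enal | C=C[C@](C)(O[Si](CC)(CC)CC)CCC=O | intermediate
27 | (R,E)-1-[4-methyl-4-(triethylsilyloxy)hexa-1,5-dien-1-yl]piperidine | C=C[C@](C)(O[Si](CC)(CC)CC)C/C=C/N1CCCCC1 | intermediate
28 | (R)-3-methyl-3-(triethylsilyloxy)pent-4-enal | C=C[C@](C)(O[Si](CC)(CC)CC)CC=O | intermediate
29 | (R)-3-methyl-3-(triethylsilyloxy)pent-4-en-1-ol | C=C[C@](C)(O[Si](CC)(CC)CC)CCO | intermediate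
30 | (R)-triethyl[(5-iodo-3-methylpent-1-en-3-yl)oxy]silane | C=C[C@](C)(O[Si](CC)(CC)CC)CCI | intermediate
31 | (R)-[3-methyl-3-(triethylsilyloxy)pent-4-en-1-yl]triphenylphosphonium iodide | C=C[C@](C)(O[Si](CC)(CC)CC)CC[P+](c1ccccc1)(c1ccccc1)c1ccccc1.[I-] | intermediate
32 | (R)-[3-methyl-3-(triethylsilyloxy)pent-4-en-1-ylidene]triphenylphosphorane | C=C[C@](C)(O[Si](CC)(CC)CC)CC=P(c1ccccc1)(c1ccccc1)c1ccccc1 | intermediate
33 | (13R)-13-(triethylsilyloxy)-8,9-secolabda-9(11)Z,14-dien-8(17)-yn-19-yl tiglate | C#CCC[C@H]1[C@@](C)(COC(=O)/C(C)=C/C)CCC[C@@]1(/C=C\C[C@@](C)(O[Si](CC)(CC)CC)C=C)C | intermediate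
34 | (13R)-13-(triethylsilyloxy)labda-8(17),14-dien-19-yl tiglate (5α-H, 9α-H, 10β-CH3, 4α-CH3) | C=C[C@](C)(O[Si](CC)(CC)CC)CC[C@H]1C(=C)CC[C@H]2[C@@](C)(COC(=O)/C(C)=C/C)CCC[C@]12C | intermediate
35 | CNP0313179.1, (13R)-13-hydroxylabda-8(17),14-dien-19-yl (E)-2-methylbut-2-enoate | C=C[C@](C)(O)CC[C@H]1C(=C)CC[C@H]2[C@@](C)(COC(=O)/C(C)=C/C)CCC[C@]12C | target

**Step count**
Total: 25 steps. Longest linear sequence: 18 steps (steps 3–17 and 23–25, from pent-4-yn-1-ol).

**Steps most likely to fail**

1. Step 24 (ring B closure).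
What may go wrong: hydropalladation followed by silane reduction of the alkyne may outrun the 6-exo insertion into the hindered, Z-configured C9=C11 bond next to the quaternary C10. Insertion through a non-chair arrangement would erode control at C9.
Fallback (radical instead of organopalladium ring closure): setting out from enyne 33, Bu3SnH and AIBN in benzene at 80 °C add a stannyl radical to C17. The C8 alkenyl radical closes 6-exo on C9 and the C11 radical is reduced, which should give the 17-tributylstannyl derivative of 34 F1. Protodestannylation on silica gel in CH2Cl2 then gives 34, where the route is rejoined.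

2. Step 7 (key cycloaddition).
What may go wrong: the two faces of the bound enal may be poorly discriminated, or material may leak through the exo mode or the para regiochemistry, because the α-substituent is bulky and the diene carries two Lewis-basic ethers. An exo adduct formed on the same enal face would fall into the enantiomeric series once the two arms are assigned, so endo selectivity is required.
Fallback (resolution instead of asymmetric catalysis, same cycloaddition): setting out from 3 and 9, Me2AlCl in CH2Cl2 at −78 °C should give the endo adduct as the racemate, that is 10 together with its antipode F2. Condensation with (1R,2R)-N,N′-dimethyl-1,2-diphenylethane-1,2-diamine (4 Å MS, CH2Cl2) converts the pair into the diastereomeric aminals, the aminal of 10 F3 and the aminal of the antipode F4, to be separated by chromatography. Hydrolysis of F3 (0.5 M aq. HCl, Et2O) returns 10, where the route is rejoined.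

3. Step 11 (C4 configuration).
What may go wrong: facial control may be lost, because the directing hydroxyl sits on the alkene carbon itself and can deliver methylene to either face, so the outcome rests on the steric bias of ring A alone.
Fallback (reagent control instead of substrate control): setting out from 15, Zn(CH2I)2·DME is used with the stoichiometric chiral controller (4R,5R)-2-butyl-N,N,N′,N′-tetramethyl-1,3,2-dioxaborolane-4,5-dicarboxamide (CH2Cl2, −10 → 23 °C). Its boronate complex with the allylic alkoxide should deliver methylene to the α face and give 16 directly, where the route is rejoined; no new compound is made (F0).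

**Further compounds**
F1 | step 24 | 17-(tributylstannyl) derivative of 34 (exocyclic alkenylstannane, mixture of C8=C17 isomers) | C=C[C@](C)(O[Si](CC)(CC)CC)CC[C@H]1C(=C[Sn](CCCC)(CCCC)CCCC)CC[C@H]2[C@@](C)(COC(=O)/C(C)=C/C)CCC[C@]12C
F2 | step 7 | antipode of 10, (1S,2R)-2-[3-(4-methoxybenzyloxy)propyl]-3-[(4-methoxybenzyloxy)methyl]-1-[(triisopropylsilyloxy)methyl]cyclohex-3-ene-1-carbaldehyde | COc1ccc(COCCC[C@@H]2C(COCc3ccc(OC)cc3)=CCC[C@]2(CO[Si](C(C)C)(C(C)C)C(C)C)C=O)cc1
F3 | step 7 | aminal of 10 with (1R,2R)-N,N′-dimethyl-1,2-diphenylethane-1,2-diamine (1,3-dimethyl-4,5-diphenylimidazolidin-2-yl group in place of CHO) | COc1ccc(COCCC[C@H]2C(COCc3ccc(OC)cc3)=CCC[C@@]2(CO[Si](C(C)C)(C(C)C)C(C)C)C4N(C)[C@H](c5ccccc5)[C@@H](c5ccccc5)N4C)cc1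
F4 | step 7 | aminal of F2 with (1R,2R)-N,N′-dimethyl-1,2-diphenylethane-1,2-diamine | COc1ccc(COCCC[C@@H]2C(COCc3ccc(OC)cc3)=CCC[C@]2(CO[Si](C(C)C)(C(C)C)C(C)C)C4N(C)[C@H](c5ccccc5)[C@@H](c5ccccc5)N4C)cc1
F0 | step 11 | none | none
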